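I count in millimolar, so a chain length is one concentration divided by another.

all flasks: protic impurity 0.200 mM; initiator 1.0 mM; time 40 s
- ochre: free monomer 10 mM
- blue: free monomer 40 mM

    free monomer → decomposition product (k1 = 2.8 × 10⁻⁵ s⁻¹)
    free monomer + living end → monomer in chains + living end, rate k2*[living end]*[free monomer] (k2 = 130 M⁻¹ s⁻¹)
    monomer in chains + living end → free monomer + living end, rate k3*[living end] as long as [monomer in chains] is above zero (k3 = 0.66 s⁻¹)
    initiator + monomer in chains → spent initiator (k4 = 17 M⁻¹ s⁻¹)
    free monomer + initiator → living end + monomer in chains (k5 = 140 M⁻¹ s⁻¹)
    protic impurity + free monomer → quenched substrate (k6 = 43 M⁻¹ s⁻¹)

- the average divides the monomer in chains by the number of chains begun, living and dead together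
- run time (ochre): 40 s

- which of the two ends with the longer chains by the average number of monomer units in a chain (chains begun, living or dead) ("neither" if they lie within 10 %) (ochre / blue / neither)
- average number of monomer units in a chain (chains begun, living or dead) at the end, ochre
- average number of monomer units in a chain (chains begun, living or dead) at the end, blue

The quantity I carry is the floor of the free monomer, 5.08 mM: the [free monomer] at which addition to a living end runs as fast as loss from it. It is the usual equilibrium monomer concentration. Both rates carry [living end], so [living end] cancels from the floor.

I solve the two ends and join them. At the start of ochre the initiator has a half-life of 0.495 s, far shorter than the run, so I set [living end] equal to the initiator charged. Late on, the free monomer sits on the floor, the protic impurity has taken its charge one for one, and the chains hold the rest. Between the ends, the excess over the floor falls pseudo-first-order, with time constant 7.69 s.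

Now the settings. The floor holds back the same amount in both flasks, so charging 4.00 times the free monomer in blue multiplies my length by 7.35. More initiator divides the same monomer among more chains and shortens the time constant. A longer run has little to gain: by 40 s the excess is down to 0.552 % of itself. So I reckon 4.70 units for ochre and 34.5 for blue.

The forecast says blue, with 4.7 (4.5 to 4.9) for ochre and 34.6 (33.5 to 35.5) for blue, holding that “the free monomer has almost reached its ceiling value”. My blue stands close to its figure.

The simulation gives blue, with 4.73 units in ochre and 34.6 in blue. At 40.0 s ochre holds 5.10 mM of free monomer against the floor of 5.08 mM, and monomer in chains is made 1.00 times as fast as it is used up. The neighbour of ochre charged with 0.60 mM of initiator has a longer time constant, 12.8 s, so floor and remainder give 7.52 units for it, and it ends at 7.58 units with 5.27 mM of free monomer.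

(The numbers of this flask are assumed; the run is a simulation.)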